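## Analysis of the target

Numbering used throughout: C1–C6 are the atoms of the bicyclo[3.1.0]hexan-2-one (C1 methyl-bearing bridgehead, C2 carbonyl, C3, C4, C5 hydrogen-bearing bridgehead, C6 one-carbon bridge), and the chain on C4 is C7(=C8)–C9–C10(=O)–C11–C12.

The target 36 is a cis-fused cyclopropane–cyclopentanone. C6 carries a methyl group and a 2-methoxy-3,5-dimethyl-4-pyranone; C4 carries a seven-carbon chain with an (E)-trisubstituted C7=C8 alkene, a methyl-bearing C9 and an ethyl ketone at C10. There are six stereocentres: C1, C5 and C6 on the three-membered ring (C1 and C6 quaternary and adjacent), C3 and C4 on the five-membered ring, and C9. The C6 methyl lies over the five-membered ring (endo) and the pyranone is exo, cis to the C1 methyl and H5; the C4 chain is on the convex face, the C3 methyl is trans to it, and C9 is insulated from the ring by the alkene. C9 is α to a ketone and allylic, so it can epimerise and the alkene can move into conjugation; C3 is α to the ring ketone; the acyl cyclopropane and the pyranone limit strong acid. The hard part is the fully substituted cyclopropane with two neighbouring quaternary carbons in a fixed relation to C3, C4 and the remote C9. The strategy rests on one feature: C2 is bonded to quaternary C1 while C5 carries hydrogen, which is the formal addition of the formyl C–H bond of a C2 aldehyde across the C1=C5 bond of a cyclopropene that already holds C6. In the cis-fused product H5 is cis to the C1 methyl and trans to C2, so acyl carbon and hydrogen must arrive on opposite faces of that double bond. This rules out suprafacial delivery from a metal acyl hydride (for example from a cationic monovalent rhodium complex such as [Rh(dppe)]ClO4, which would have to end in a trans-fused bicycle) and calls for a stepwise acyl radical addition.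

## Retrosynthetic reasoning

**C10 oxidation level (36 ⇐ 35 ⇐ 34).** No skeletal bond is cut. The C10 ketone is carried as a silyl-protected carbinol until the last step, because a β,γ-unsaturated ketone with a stereocentre between carbonyl and alkene would not survive enolate chemistry, fluoride or base. The forward steps are a desilylation and a neutral oxidation.

**Pyranone (34 ⇐ 33 ⇐ 32 ⇐ 31 ⇐ 29 + 30).** The ring O–C(=O) bond and the bond between the carbon attached to C6 and the γ-carbon of the keto ester 30 are cut. This builds the heterocycle from a commercial five-carbon unit and a non-enolisable aldehyde on C6. The forward aldol must choose the aldehyde over the hindered C2 ketone, and the cyclisation and O-methylation must give the 2-methoxy-4-pyranone.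

**C6 arm (29 ⇐ 28 ⇐ 27).** The formyl group is traced back to a silyloxymethyl group. This is a redox detour, accepted for two reasons: an ester or aldehyde on C6 would not survive the lithiation that completes the cyclopropene, and a bulky CH2OSi group is needed next to a methyl group to differentiate the cyclopropene faces in the key step. A primary tert-butyldimethylsilyl ether is chosen so that it can be removed beside the secondary triisopropylsilyl ether at C10.

**Key disconnection, C1–C2 (27 ⇐ 26).** Cutting the bond between the carbonyl and quaternary C1 opens the five-membered ring and leaves aldehyde 26, in which C3, C4, the whole side chain and C6 are already in place. No other cut of the bicycle keeps all six stereocentres in the precursor. The forward reaction has to add the formyl C–H bond across C1=C5 with acyl on the face of the C6 methyl and hydrogen on the opposite face at C5; only a stepwise radical sequence can do this, and ring strain supplies the driving force that a 5-endo closure onto an ordinary alkene lacks.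

**Cyclopropene (26 ⇐ 25 ⇐ 24 ⇐ 22 ⇐ 21 ⇐ 20 ⇐ 17 + 19).** The C1–CH3 bond is cut first (24 ⇐ 22), then C5–C6 and C1–C6 together (20 ⇐ 17 + 19). Carbene transfer from an α-alkyl diazo ester is reliable and catalyst-controlled with 1-alkynes but not with internal alkynes, so the ring is made on a terminal alkyne and the C1 methyl is added afterwards through the acidic vinylic C–H bond. The ester of 20 becomes the CH2O arm, and 19 comes from 18 in one step.

**C3–C4 bond (17 ⇐ 16 ⇐ 15 ⇐ 12).** A [3,3]-sigmatropic disconnection of the C3–C4 bond leads to the allylic propanoate 12. The forward ester-enolate Claisen rearrangement has to do three things at once: transfer the C8 carbinol configuration to C4, set C3 through the ketene acetal geometry, and form the (E)-C7=C8 alkene. The alkyne on C4 is small and sits equatorial in the chair.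

**Allylic ester (12 ⇐ 11 ⇐ 8 + 9; 8 ⇐ 7 ⇐ 6 ⇐ 3 + 4; 3 ⇐ 1 + 2).** The propanoyl group and the C10 hydrogen both come from propanal 9 in a reductive acyl transfer on hydroxy ketone 8, which also differentiates the two oxygens. The C8–C9 bond is cut as an auxiliary-controlled aldol between 4 and enynal 3, which sets C9 (kept to the end) and C8 (relayed to C3 and C4). The C4=C7 bond of 3 is an olefination of 1 with 2.

## Alternatives that were turned down

**Alternative 1:** The C4–C5 and C1–C6 bonds are traced to a 4,4-disubstituted cyclohexenone made by dearomatisation of a benzoate and an enzymatic alkene reduction; irradiation contracts the ring to the keto ester A1.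
- For it: three cyclopropane stereocentres arise in one stereospecific photochemical step of a long-known class, from a cheap aromatic, and C6 arrives with a carbon at the ester level for the pyranone. On precedent for the ring-forming step and on step count to the bicycle it is stronger than the chosen route.
- Against it: A1 has only CH2 at C4. The seven-carbon chain with C9 must be attached afterwards at a carbon β to the ketone, which means desaturation to a bicyclo[3.1.0]hex-3-en-2-one (photolabile and prone to open to a phenol) and conjugate addition of a stereodefined trisubstituted alkenyl metal, with C3 then set by enolate protonation. An ester on the migrating quaternary carbon also slows this type of rearrangement.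
- Comparison: the chosen strategy offers C3, C4, C9 and the complete chain fixed before the ring exists, by one aldol and one sigmatropic step, so no carbon–carbon bond has to be made on the strained ketone.

**Alternative 2:** Both exocyclic bonds at C6 are cut, back to a gem-dibromocyclopropane from a silyloxy methylcyclopentene; an alkenyl cuprate exchanges the exo bromine, one alkenyl group shifts to carbon, and a methyl electrophile caps the cyclopropyl copper to give A2.
- For it: it is designed exactly for the crowded quaternary C6, the bicyclic shape decides exo against endo, and the butenyl group is a latent ethyl ketone for the pyranone. On precedent for C6 it is stronger than the chosen route.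
- Against it: A2 has no substituent at C3 or C4 and no C2 carbonyl. C3 methyl and the C4 chain again need an enone and a conjugate addition; the absolute configuration needs a resolved or asymmetric carbinol; the pyranone must be grown from an ethyl ketone next to a quaternary centre.
- Comparison: it is longer after the key step and weaker on C3, C4 and C9; the chosen strategy gives those centres early and keeps the end game to known pyranone chemistry.

**Alternative 3:** C1–C5 and C5–C6 are cut, back to a silyloxy 1,5-enyne with a tetrasubstituted alkene; a cationic phosphine–gold catalyst (monovalent gold) closes both rings to A3.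
- For it: it is catalytic, mild and stereospecific (alkene geometry becomes the C6 configuration), it builds both carbocycles in one step, and it leaves a C3=C4 alkene as a handle. Its key step is better precedented than the radical closure used here and it is stronger on that point.
- Against it: it needs a geometrically pure tetrasubstituted alkene as the only source of the C6 configuration, and the C4 chain with C9 must still be joined late by oxidation to the cyclopropyl enone and conjugate addition, with C3 set by protonation.
- Comparison: overall length is similar. The chosen strategy avoids the tetrasubstituted alkene and the late fragment union, and sets C6 by a catalyst in a known carbene transfer that then controls C1.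

Key step: step 17

Assumption: Rh2(S-NTTL)4 is taken to deliver the (1R)-cyclopropene 20; if the sense of induction with this alkyne is the opposite, the enantiomeric catalyst Rh2(R-NTTL)4 is used in the same step.

Assumption: the carbinol carbon C10 is a spectator that becomes the ketone in step 25; it is carried in the (S) configuration that step 5 delivers.

## Route

Step 1
Reactants: 1 3-(trimethylsilyl)prop-2-ynal; 2 2-(triphenyl-λ5-phosphanylidene)propanal
Product: 3 (2E)-2-methyl-5-(trimethylsilyl)pent-2-en-4-ynal
Conditions: CH2Cl2, 0 °C → rt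
Reagents that add atoms: none
Why: Wittig olefination with a formyl-stabilised ylide; only the ynal is electrophilic enough to react, and reversible adduct formation with a stabilised ylide should give the (E)-enal (alkynyl trans to formyl).

Step 2
Reactants: 3; 4 (4R)-4-benzyl-3-propanoyl-1,3-oxazolidin-2-one
Product: 6 (4R)-4-benzyl-3-[(2R,3R,4E)-3-hydroxy-2,4-dimethyl-7-(trimethylsilyl)hept-4-en-6-ynoyl]-1,3-oxazolidin-2-one, via boron enolate 5 (not isolated)
Conditions: Bu2BOTf, iPr2NEt, CH2Cl2, −78 → 0 °C; then 3, −78 → 0 °C; pH 7 buffer/MeOH/H2O2, 0 °C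
Reagents that add atoms: none
Why: Auxiliary-controlled syn-aldol addition (Evans aldol): the (Z)-boron enolate 5 reacts through a closed chair transition state on the face away from the benzyl group, which sets C9 and the C8 carbinol (both R, syn).

Step 3
Reactants: 6
Product: 7 (2R,3R,4E)-3-hydroxy-N-methoxy-N,2,4-trimethyl-7-(trimethylsilyl)hept-4-en-6-ynamide
Conditions: MeNH(OMe)·HCl, AlMe3, CH2Cl2, −20 → 0 °C
Reagents that add atoms: N,O-dimethylhydroxylamine hydrochloride, Cl.CNOC
Why: Aluminium-amide aminolysis of the imide (Weinreb amide formation); the free β-hydroxyl directs attack to the exocyclic carbonyl and the auxiliary is released, without base that could epimerise C9.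

Step 4
Reactants: 7
Product: 8 (4R,5R,6E)-5-hydroxy-4,6-dimethyl-9-(trimethylsilyl)non-6-en-8-yn-3-one
Conditions: EtMgBr (3 equiv), THF, 0 °C; aq. NH4Cl
Reagents that add atoms: ethylmagnesium bromide, CC[Mg]Br
Why: Grignard addition to an N-methoxy-N-methylamide stops at the chelated tetrahedral adduct, so the ethyl ketone appears only on work-up; the magnesium alkoxide formed first protects the aldol from retro-aldol cleavage.

Step 5
Reactants: 8; 9 propanal
Product: 11 (3S,4S,5R,6E)-3-hydroxy-4,6-dimethyl-9-(trimethylsilyl)non-6-en-8-yn-5-yl propanoate, via samarium hemiacetal 10 (not isolated)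
Conditions: SmI2 (0.3 equiv), 9 (6 equiv), THF, −10 °C
Reagents that add atoms: none
Why: Evans–Tishchenko reduction: a trivalent samarium alkoxide holds hemiacetal 10 and the ketone in a chair-like array and hydride passes intramolecularly to C10, giving the 1,3-anti alcohol. In the same event the propanoyl group ends on the C8 oxygen, so the ketone is masked, the two oxygens are differentiated and the ester needed for step 7 is installed.

Step 6
Reactants: 11
Product: 12 (3S,4R,5R,6E)-4,6-dimethyl-3-[(triisopropylsilyl)oxy]-9-(trimethylsilyl)non-6-en-8-yn-5-yl propanoate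
Conditions: iPr3SiOTf, 2,6-lutidine, CH2Cl2, −78 → 0 °C
Reagents that add atoms: triisopropylsilyl trifluoromethanesulfonate, CC(C)[Si](C(C)C)(C(C)C)OS(=O)(=O)C(F)(F)F
Why: Silylation of a hindered secondary alcohol with a silyl triflate and a non-nucleophilic base; the cold, weakly basic medium avoids 1,3-acyl migration. The triisopropylsilyl ether outlasts every later desilylation until step 24.

Step 7
Reactants: 12
Product: 15 (2S,3S,4E,6R,7S)-3-ethynyl-2,4,6-trimethyl-7-[(triisopropylsilyl)oxy]non-4-enoic acid, via silyl ketene acetal 13 (not isolated), via silyl ester 14 (not isolated)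
Conditions: LiN(iPr)2, THF, −78 °C; Me3SiCl, −78 → 60 °C; K2CO3, MeOH, 0 °C → rt; 1 M HCl to pH 3
Reagents that add atoms: none
Why: Ireland–Claisen rearrangement: kinetic enolisation in THF and silylation give ketene acetal 13 with the methyl group cis to the allylic oxygen. The chair transition state with the C9 branch equatorial transfers the C8 configuration to C4, sets the C3 methyl anti to the alkynyl group and creates the (E)-C7=C8 alkene. Methanolysis with K2CO3 then cleaves the silyl ester and the alkynyl C–Si bond of 14.

Step 8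
Reactants: 15
Product: 16 (2S,3S,4E,6R,7S)-3-ethynyl-2,4,6-trimethyl-7-[(triisopropylsilyl)oxy]non-4-en-1-ol
Conditions: LiAlH4, Et2O, 0 °C → rt
Reagents that add atoms: none
Why: Hydride reduction of the carboxylic acid to the primary alcohol; the carboxylate cannot enolise, so C3 is safe, and the isolated alkyne, alkene and silyl ether are inert.

Step 9
Reactants: 16
Product: 17 triethyl{[(2S,3S,4E,6R,7S)-3-ethynyl-2,4,6-trimethyl-7-[(triisopropylsilyl)oxy]non-4-en-1-yl]oxy}silane
Conditions: Et3SiCl, imidazole, CH2Cl2, 0 °C
Reagents that add atoms: chlorotriethylsilane, CC[Si](Cl)(CC)CC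
Why: Silyl ether formation; the triethylsilyl group prevents O–H insertion of the carbene in step 11 and can later be removed beside the two bulkier silyl ethers.

Step 10
Reactants: 18 ethyl 2-methyl-3-oxobutanoate
Product: 19 ethyl 2-diazopropanoate
Conditions: 4-acetamidobenzenesulfonyl azide, DBU, MeCN, 0 °C → rt; used as a toluene solution
Reagents that add atoms: 4-acetamidobenzenesulfonyl azide, CC(=O)Nc1ccc(cc1)S(=O)(=O)N=[N+]=[N-]
Why: Deacylative diazo transfer (Regitz type): the enolate of 18 adds to the sulfonyl azide and the acetyl group is expelled onto the sulfonamide nitrogen.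

Step 11
Reactants: 17; 19
Product: 20 ethyl (1R)-1-methyl-2-{(2S,3R,4E,6R,7S)-2,4,6-trimethyl-1-[(triethylsilyl)oxy]-7-[(triisopropylsilyl)oxy]non-4-en-3-yl}cycloprop-2-ene-1-carboxylate
Conditions: Rh2(S-NTTL)4 [dirhodium tetrakis(N-1,8-naphthaloyl-(S)-tert-leucinate)] (1 mol %), toluene, −78 °C, slow addition of 19 (3 equiv)
Reagents that add atoms: none
Why: Dirhodium-carbene [2+1] addition to a 1-alkyne, a known reaction of α-alkyl-α-diazo esters with this family of bulky imido-carboxylate catalysts. Low temperature and the crowded ligand sphere should favour alkyne capture over 1,2-hydride migration, the catalyst should select the carbene face and so fix C6, and the hindered trisubstituted alkene should not compete.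

Step 12
Reactants: 20
Product: 21 [(1R)-1-methyl-2-{(2S,3R,4E,6R,7S)-2,4,6-trimethyl-1-[(triethylsilyl)oxy]-7-[(triisopropylsilyl)oxy]non-4-en-3-yl}cycloprop-2-en-1-yl]methanol
Conditions: iBu2AlH (2.5 equiv), CH2Cl2, −78 °C; aq. potassium sodium tartrate (KNaC4H4O6)
Reagents that add atoms: none
Why: Ester to primary alcohol with an aluminium hydride at −78 °C; the cold, non-acidic conditions avoid alkoxide-directed hydroalumination and acid-induced opening of the cyclopropene.

Step 13
Reactants: 21
Product: 22 tert-butyl{[(1R)-1-methyl-2-{(2S,3R,4E,6R,7S)-2,4,6-trimethyl-1-[(triethylsilyl)oxy]-7-[(triisopropylsilyl)oxy]non-4-en-3-yl}cycloprop-2-en-1-yl]methoxy}dimethylsilane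
Conditions: tBuMe2SiCl, imidazole, DMF, rt
Reagents that add atoms: tert-butylchlorodimethylsilane, CC(C)(C)[Si](C)(C)Cl
Why: Silylation of the neopentyl-type alcohol under basic conditions; the resulting silyloxymethyl group is the bulky C6 substituent that differentiates the two faces of the cyclopropene in step 17.

Step 14
Reactants: 22
Product: 24 tert-butyl{[(1R)-1,2-dimethyl-3-{(2S,3R,4E,6R,7S)-2,4,6-trimethyl-1-[(triethylsilyl)oxy]-7-[(triisopropylsilyl)oxy]non-4-en-3-yl}cycloprop-2-en-1-yl]methoxy}dimethylsilane, via cyclopropenyllithium 23 (not isolated)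
Conditions: LiN(iPr)2, THF, −78 °C; MeI, −78 → 0 °C
Reagents that add atoms: iodomethane, CI
Why: The vinylic C–H bond of a cyclopropene is unusually acidic (high s character); deprotonation with a lithium amide and alkylation of cyclopropenyllithium 23 is established for 3,3-disubstituted cyclopropenes and installs the C1 methyl group.

Step 15
Reactants: 24
Product: 25 (2S,3R,4E,6R,7S)-3-[(3R)-3-{[(tert-butyldimethylsilyl)oxy]methyl}-2,3-dimethylcycloprop-1-en-1-yl]-2,4,6-trimethyl-7-[(triisopropylsilyl)oxy]non-4-en-1-ol
Conditions: pyridinium tosylate (0.2 equiv), MeOH/CH2Cl2, 0 °C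
Reagents that add atoms: none
Why: Acid-catalysed methanolysis; a primary triethylsilyl ether is cleaved much faster than the neopentyl tert-butyldimethylsilyl and the secondary triisopropylsilyl ether, and pyridinium tosylate is too weak an acid to protonate the cyclopropene.

Step 16
Reactants: 25
Product: 26 (2S,3R,4E,6R,7S)-3-[(3R)-3-{[(tert-butyldimethylsilyl)oxy]methyl}-2,3-dimethylcycloprop-1-en-1-yl]-2,4,6-trimethyl-7-[(triisopropylsilyl)oxy]non-4-enal
Conditions: Dess–Martin periodinane, pyridine, CH2Cl2, 0 °C
Reagents that add atoms: none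
Why: Dess–Martin oxidation under pyridine buffering gives the aldehyde without epimerising C3 and without touching the strained alkene; 26 is used at once.

Step 17
Reactants: 26
Product: 27 (1S,3S,4R,5S,6S)-6-{[(tert-butyldimethylsilyl)oxy]methyl}-1,3,6-trimethyl-4-{(2E,4R,5S)-4-methyl-5-[(triisopropylsilyl)oxy]hept-2-en-2-yl}bicyclo[3.1.0]hexan-2-one
Conditions: (n-Bu4N)4[W10O32] (2 mol %), MeCN, 390 nm LED, 0 °C, 0.01 M, argon
Reagents that add atoms: none
Why: Proposed new method: photoexcited decatungstate abstracts the weak, hydridic formyl hydrogen of 26 to give the C2 acyl radical, which attacks C1 of the strained C1=C5 bond in a 5-endo-trig closure (the only ring formed, the cyclopentanone); the cyclopropyl radical left at C5 then takes a hydrogen atom back from the reduced polyoxometalate or from the formyl group of another molecule of 26. The closest known reactions are decatungstate-photocatalysed radical hydroacylation of alkenes by aldehydes and acyl radical cyclisations of alkenals in exo modes; a 5-endo closure onto a cyclopropene has not been shown. It should be feasible because about half of the cyclopropene strain is released in an early transition state and because radical attack at C1 bends the C4 substituent of C5 toward the attacking carbon (trans bending), which shortens the tether, while 4-exo attack at C5 would give a strained spiro cyclobutanone and should be reversible. A stepwise radical path is required and a metal acyl hydride is not used, because H5 must end cis to the C1 methyl and trans to C2, which a concerted syn addition cannot deliver. C1 is set by attack on the cyclopropene face opposite the silyloxymethyl group of C6 (cis to the C6 methyl), and the C4 centre reinforces this, since only in that mode does the small C4 hydrogen and not the alkenyl chain point toward C6, so the chain ends on the convex face. C5 is not an independent variable: once C1–C2 exists the ring can only be cis-fused and hydrogen enters the one open lobe, cis to the C1 methyl. The step needs abstraction of the formyl hydrogen in preference to allylic and α-silyloxy C–H bonds (polarity and steric access favour the aldehyde), cyclisation faster than loss of CO from the α-branched acyl radical (low temperature) and high dilution against intermolecular addition.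

Step 18
Reactants: 27
Product: 28 (1S,3S,4R,5S,6S)-6-(hydroxymethyl)-1,3,6-trimethyl-4-{(2E,4R,5S)-4-methyl-5-[(triisopropylsilyl)oxy]hept-2-en-2-yl}bicyclo[3.1.0]hexan-2-one
Conditions: HF·pyridine, pyridine, THF, 0 °C → rt
Reagents that add atoms: none
Why: Fluoride-mediated desilylation; the primary silyl ether reacts far faster than the secondary triisopropylsilyl ether, and the pyridine buffer protects the enolisable ketone and the cyclopropane.

Step 19
Reactants: 28
Product: 29 (1S,3S,4R,5S,6S)-1,3,6-trimethyl-4-{(2E,4R,5S)-4-methyl-5-[(triisopropylsilyl)oxy]hept-2-en-2-yl}-2-oxobicyclo[3.1.0]hexane-6-carbaldehyde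
Conditions: Dess–Martin periodinane, pyridine, CH2Cl2, 0 °C → rt
Reagents that add atoms: none
Why: Dess–Martin oxidation; the new aldehyde sits on quaternary C6 and cannot epimerise.

Step 20
Reactants: 29; 30 methyl 2-methyl-3-oxopentanoate
Product: 31 methyl 5-hydroxy-2,4-dimethyl-3-oxo-5-[bicyclic residue of 29]pentanoate (diastereomer mixture at the three new centres)
Conditions: 30, NaH, THF, 0 °C; n-BuLi, 0 °C; then 29, −78 °C; aq. NH4Cl
Reagents that add atoms: none
Why: Aldol addition of the γ-carbon of doubly deprotonated 30 to the aldehyde; at −78 °C the aldehyde should react much faster than the C2 ketone, which is flanked by quaternary C1 and branched C3. The three new stereocentres are lost in steps 21 and 22.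

Step 21
Reactants: 31
Product: 32 methyl 2,4-dimethyl-3,5-dioxo-5-[bicyclic residue of 29]pentanoate
Conditions: Dess–Martin periodinane, pyridine, CH2Cl2, 0 °C → rt
Reagents that add atoms: none
Why: Dess–Martin oxidation of the β-hydroxy ketone to the 1,3,5-tricarbonyl (triketide) chain.

Step 22
Reactants: 32
Product: 33 4-hydroxy-3,5-dimethyl-6-{(1S,3S,4R,5S,6S)-1,3,6-trimethyl-4-{(2E,4R,5S)-4-methyl-5-[(triisopropylsilyl)oxy]hept-2-en-2-yl}-2-oxobicyclo[3.1.0]hexan-6-yl}-2H-pyran-2-one
Conditions: DBU, toluene, rt → 60 °C
Reagents that add atoms: none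
Why: Base-mediated cyclisation of the β,δ-diketo ester: the enol oxygen of the carbonyl next to C6 is acylated by the ester and methanol is lost, giving the 4-hydroxy-2-pyranone. C3 carries its methyl trans to the C4 chain, which should be the more stable arrangement, so reversible enolisation should not erode it.

Step 23
Reactants: 33
Product: 34 2-methoxy-3,5-dimethyl-6-{(1S,3S,4R,5S,6S)-1,3,6-trimethyl-4-{(2E,4R,5S)-4-methyl-5-[(triisopropylsilyl)oxy]hept-2-en-2-yl}-2-oxobicyclo[3.1.0]hexan-6-yl}-4H-pyran-4-one
Conditions: MeOTf, CH2Cl2, rt; aq. NaHCO3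
Reagents that add atoms: methyl trifluoromethanesulfonate, COS(=O)(=O)C(F)(F)F
Why: O-methylation with a hard alkylating agent occurs at the most basic oxygen, the lactone carbonyl, and deprotonation on work-up gives the 2-methoxy-4-pyranone and not the 4-methoxy-2-pyranone.

Step 24
Reactants: 34
Product: 35 6-{(1S,3S,4R,5S,6S)-4-[(2E,4R,5S)-5-hydroxy-4-methylhept-2-en-2-yl]-1,3,6-trimethyl-2-oxobicyclo[3.1.0]hexan-6-yl}-2-methoxy-3,5-dimethyl-4H-pyran-4-one
Conditions: 48% aq. HF, MeCN, 0 °C → rt
Reagents that add atoms: none
Why: Acidic fluoride cleavage of the secondary triisopropylsilyl ether; the methoxypyranone, the acyl cyclopropane and the alkene should tolerate aqueous HF in MeCN at this temperature.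

Step 25
Reactants: 35
Product: 36 2-methoxy-3,5-dimethyl-6-{(1S,3S,4R,5S,6S)-1,3,6-trimethyl-4-[(2E,4R)-4-methyl-5-oxohept-2-en-2-yl]-2-oxobicyclo[3.1.0]hexan-6-yl}-4H-pyran-4-one (CNP0216193.1)
Conditions: Dess–Martin periodinane, pyridine, CH2Cl2, 0 °C
Reagents that add atoms: none
Why: Dess–Martin oxidation of the C10 carbinol as the last step; the buffered, neutral medium should leave C9 and the β,γ-position of the alkene unchanged.

## Compound list

1 | 3-(trimethylsilyl)prop-2-ynal | C[Si](C)(C)C#CC=O | starting material
2 | 2-(triphenyl-λ5-phosphanylidene)propanal | CC(C=O)=P(c1ccccc1)(c1ccccc1)c1ccccc1 | starting material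
3 | (2E)-2-methyl-5-(trimethylsilyl)pent-2-en-4-ynal | C[Si](C)(C)C#C/C=C(\C)C=O | intermediate
4 | (4R)-4-benzyl-3-propanoyl-1,3-oxazolidin-2-one | CCC(=O)N1[C@H](Cc2ccccc2)COC1=O | starting material
5 | (4R)-4-benzyl-3-[(1Z)-1-(dibutylboranyloxy)prop-1-en-1-yl]-1,3-oxazolidin-2-one (boron enolate, not isolated) | C/C=C(\OB(CCCC)CCCC)N1[C@H](Cc2ccccc2)COC1=O | intermediate
6 | (4R)-4-benzyl-3-[(2R,3R,4E)-3-hydroxy-2,4-dimethyl-7-(trimethylsilyl)hept-4-en-6-ynoyl]-1,3-oxazolidin-2-one | O=C1OC[C@@H](Cc2ccccc2)N1C(=O)[C@H](C)[C@@H](O)/C(C)=C/C#C[Si](C)(C)C | intermediate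
7 | (2R,3R,4E)-3-hydroxy-N-methoxy-N,2,4-trimethyl-7-(trimethylsilyl)hept-4-en-6-ynamide | CON(C)C(=O)[C@H](C)[C@@H](O)/C(C)=C/C#C[Si](C)(C)C | intermediate
8 | (4R,5R,6E)-5-hydroxy-4,6-dimethyl-9-(trimethylsilyl)non-6-en-8-yn-3-one | CCC(=O)[C@H](C)[C@@H](O)/C(C)=C/C#C[Si](C)(C)C | intermediate
9 | propanal | CCC=O | starting material
10 | (4R,5R,6E)-5-(1-hydroxypropoxy)-4,6-dimethyl-9-(trimethylsilyl)non-6-en-8-yn-3-one (hemiacetal, samarium-bound, not isolated) | CCC(=O)[C@H](C)[C@@H](OC(O)CC)/C(C)=C/C#C[Si](C)(C)C | intermediate
11 | (3S,4S,5R,6E)-3-hydroxy-4,6-dimethyl-9-(trimethylsilyl)non-6-en-8-yn-5-yl propanoate | CC[C@H](O)[C@H](C)[C@@H](OC(=O)CC)/C(C)=C/C#C[Si](C)(C)C | intermediate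
12 | (3S,4R,5R,6E)-4,6-dimethyl-3-[(triisopropylsilyl)oxy]-9-(trimethylsilyl)non-6-en-8-yn-5-yl propanoate | CC[C@H](O[Si](C(C)C)(C(C)C)C(C)C)[C@H](C)[C@@H](OC(=O)CC)/C(C)=C/C#C[Si](C)(C)C | intermediate
13 | (E)-trimethylsilyl ketene acetal of 12 (methyl cis to the allylic oxygen; not isolated) | CC[C@H](O[Si](C(C)C)(C(C)C)C(C)C)[C@H](C)[C@@H](O/C(=C\C)O[Si](C)(C)C)/C(C)=C/C#C[Si](C)(C)C | intermediate
14 | trimethylsilyl ester of 15 that still carries Me3Si on the alkyne terminus (not isolated) | CC[C@H](O[Si](C(C)C)(C(C)C)C(C)C)[C@H](C)/C=C(\C)[C@H](C#C[Si](C)(C)C)[C@H](C)C(=O)O[Si](C)(C)C | intermediate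
15 | (2S,3S,4E,6R,7S)-3-ethynyl-2,4,6-trimethyl-7-[(triisopropylsilyl)oxy]non-4-enoic acid | CC[C@H](O[Si](C(C)C)(C(C)C)C(C)C)[C@H](C)/C=C(\C)[C@H](C#C)[C@H](C)C(=O)O | intermediate
16 | (2S,3S,4E,6R,7S)-3-ethynyl-2,4,6-trimethyl-7-[(triisopropylsilyl)oxy]non-4-en-1-ol | CC[C@H](O[Si](C(C)C)(C(C)C)C(C)C)[C@H](C)/C=C(\C)[C@H](C#C)[C@H](C)CO | intermediate
17 | triethyl{[(2S,3S,4E,6R,7S)-3-ethynyl-2,4,6-trimethyl-7-[(triisopropylsilyl)oxy]non-4-en-1-yl]oxy}silane | CC[C@H](O[Si](C(C)C)(C(C)C)C(C)C)[C@H](C)/C=C(\C)[C@H](C#C)[C@H](C)CO[Si](CC)(CC)CC | intermediate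
18 | ethyl 2-methyl-3-oxobutanoate | CCOC(=O)C(C)C(C)=O | starting material
19 | ethyl 2-diazopropanoate | CCOC(=O)C(C)=[N+]=[N-] | intermediate
20 | ethyl (1R)-1-methyl-2-{(2S,3R,4E,6R,7S)-2,4,6-trimethyl-1-[(triethylsilyl)oxy]-7-[(triisopropylsilyl)oxy]non-4-en-3-yl}cycloprop-2-ene-1-carboxylate | CC[C@H](O[Si](C(C)C)(C(C)C)C(C)C)[C@H](C)/C=C(\C)[C@H](C1=C[C@@]1(C)C(=O)OCC)[C@H](C)CO[Si](CC)(CC)CC | intermediate
21 | [(1R)-1-methyl-2-{(2S,3R,4E,6R,7S)-2,4,6-trimethyl-1-[(triethylsilyl)oxy]-7-[(triisopropylsilyl)oxy]non-4-en-3-yl}cycloprop-2-en-1-yl]methanol | CC[C@H](O[Si](C(C)C)(C(C)C)C(C)C)[C@H](C)/C=C(\C)[C@H](C1=C[C@@]1(C)CO)[C@H](C)CO[Si](CC)(CC)CC | intermediate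
22 | tert-butyldimethylsilyl ether of 21 | CC[C@H](O[Si](C(C)C)(C(C)C)C(C)C)[C@H](C)/C=C(\C)[C@H](C1=C[C@@]1(C)CO[Si](C)(C)C(C)(C)C)[C@H](C)CO[Si](CC)(CC)CC | intermediate
23 | cyclopropenyllithium from 22, lithium on the vinylic carbon (not isolated) | CC[C@H](O[Si](C(C)C)(C(C)C)C(C)C)[C@H](C)/C=C(\C)[C@H](C1=C([Li])[C@@]1(C)CO[Si](C)(C)C(C)(C)C)[C@H](C)CO[Si](CC)(CC)CC | intermediate
24 | tert-butyl{[(1R)-1,2-dimethyl-3-{(2S,3R,4E,6R,7S)-2,4,6-trimethyl-1-[(triethylsilyl)oxy]-7-[(triisopropylsilyl)oxy]non-4-en-3-yl}cycloprop-2-en-1-yl]methoxy}dimethylsilane | CC[C@H](O[Si](C(C)C)(C(C)C)C(C)C)[C@H](C)/C=C(\C)[C@H](C1=C(C)[C@@]1(C)CO[Si](C)(C)C(C)(C)C)[C@H](C)CO[Si](CC)(CC)CC | intermediate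
25 | (2S,3R,4E,6R,7S)-3-[(3R)-3-{[(tert-butyldimethylsilyl)oxy]methyl}-2,3-dimethylcycloprop-1-en-1-yl]-2,4,6-trimethyl-7-[(triisopropylsilyl)oxy]non-4-en-1-ol | CC[C@H](O[Si](C(C)C)(C(C)C)C(C)C)[C@H](C)/C=C(\C)[C@H](C1=C(C)[C@@]1(C)CO[Si](C)(C)C(C)(C)C)[C@H](C)CO | intermediate
26 | (2S,3R,4E,6R,7S)-3-[(3R)-3-{[(tert-butyldimethylsilyl)oxy]methyl}-2,3-dimethylcycloprop-1-en-1-yl]-2,4,6-trimethyl-7-[(triisopropylsilyl)oxy]non-4-enal (key-step precursor) | CC[C@H](O[Si](C(C)C)(C(C)C)C(C)C)[C@H](C)/C=C(\C)[C@H](C1=C(C)[C@@]1(C)CO[Si](C)(C)C(C)(C)C)[C@H](C)C=O | intermediate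
27 | (1S,3S,4R,5S,6S)-6-{[(tert-butyldimethylsilyl)oxy]methyl}-1,3,6-trimethyl-4-{(2E,4R,5S)-4-methyl-5-[(triisopropylsilyl)oxy]hept-2-en-2-yl}bicyclo[3.1.0]hexan-2-one (key-step product) | CC[C@H](O[Si](C(C)C)(C(C)C)C(C)C)[C@H](C)/C=C(\C)[C@H]1[C@H](C)C(=O)[C@@]2(C)[C@@H]1[C@]2(C)CO[Si](C)(C)C(C)(C)C | intermediate
28 | (1S,3S,4R,5S,6S)-6-(hydroxymethyl)-1,3,6-trimethyl-4-{(2E,4R,5S)-4-methyl-5-[(triisopropylsilyl)oxy]hept-2-en-2-yl}bicyclo[3.1.0]hexan-2-one | CC[C@H](O[Si](C(C)C)(C(C)C)C(C)C)[C@H](C)/C=C(\C)[C@H]1[C@H](C)C(=O)[C@@]2(C)[C@@H]1[C@]2(C)CO | intermediate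
29 | (1S,3S,4R,5S,6S)-1,3,6-trimethyl-4-{(2E,4R,5S)-4-methyl-5-[(triisopropylsilyl)oxy]hept-2-en-2-yl}-2-oxobicyclo[3.1.0]hexane-6-carbaldehyde | CC[C@H](O[Si](C(C)C)(C(C)C)C(C)C)[C@H](C)/C=C(\C)[C@H]1[C@H](C)C(=O)[C@@]2(C)[C@@H]1[C@]2(C)C=O | intermediate
30 | methyl 2-methyl-3-oxopentanoate | CCC(=O)C(C)C(=O)OC | starting material
31 | methyl 5-hydroxy-2,4-dimethyl-3-oxo-5-[bicyclic residue]pentanoate; bicycle and chain configured as in 29, three new centres as a mixture | CC[C@H](O[Si](C(C)C)(C(C)C)C(C)C)[C@H](C)/C=C(\C)[C@H]1[C@H](C)C(=O)[C@@]2(C)[C@@H]1[C@]2(C)C(O)C(C)C(=O)C(C)C(=O)OC | intermediate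
32 | methyl 2,4-dimethyl-3,5-dioxo-5-[bicyclic residue]pentanoate; bicycle and chain configured as in 29 | CC[C@H](O[Si](C(C)C)(C(C)C)C(C)C)[C@H](C)/C=C(\C)[C@H]1[C@H](C)C(=O)[C@@]2(C)[C@@H]1[C@]2(C)C(=O)C(C)C(=O)C(C)C(=O)OC | intermediate
33 | 4-hydroxy-3,5-dimethyl-6-{(1S,3S,4R,5S,6S)-1,3,6-trimethyl-4-{(2E,4R,5S)-4-methyl-5-[(triisopropylsilyl)oxy]hept-2-en-2-yl}-2-oxobicyclo[3.1.0]hexan-6-yl}-2H-pyran-2-one | CC[C@H](O[Si](C(C)C)(C(C)C)C(C)C)[C@H](C)/C=C(\C)[C@H]1[C@H](C)C(=O)[C@@]2(C)[C@@H]1[C@]2(C)C1=C(C)C(O)=C(C)C(=O)O1 | intermediate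
34 | 2-methoxy-3,5-dimethyl-6-{(1S,3S,4R,5S,6S)-1,3,6-trimethyl-4-{(2E,4R,5S)-4-methyl-5-[(triisopropylsilyl)oxy]hept-2-en-2-yl}-2-oxobicyclo[3.1.0]hexan-6-yl}-4H-pyran-4-one | CC[C@H](O[Si](C(C)C)(C(C)C)C(C)C)[C@H](C)/C=C(\C)[C@H]1[C@H](C)C(=O)[C@@]2(C)[C@@H]1[C@]2(C)c1oc(OC)c(C)c(=O)c1C | intermediate
35 | 6-{(1S,3S,4R,5S,6S)-4-[(2E,4R,5S)-5-hydroxy-4-methylhept-2-en-2-yl]-1,3,6-trimethyl-2-oxobicyclo[3.1.0]hexan-6-yl}-2-methoxy-3,5-dimethyl-4H-pyran-4-one | CC[C@H](O)[C@H](C)/C=C(\C)[C@H]1[C@H](C)C(=O)[C@@]2(C)[C@@H]1[C@]2(C)c1oc(OC)c(C)c(=O)c1C | intermediate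
36 | 2-methoxy-3,5-dimethyl-6-{(1S,3S,4R,5S,6S)-1,3,6-trimethyl-4-[(2E,4R)-4-methyl-5-oxohept-2-en-2-yl]-2-oxobicyclo[3.1.0]hexan-6-yl}-4H-pyran-4-one (CNP0216193.1) | CCC(=O)[C@H](C)/C=C(\C)[C@H]1[C@H](C)C(=O)[C@@]2(C)[C@@H]1[C@]2(C)c1oc(OC)c(C)c(=O)c1C | target

## Step count and least certain steps

Total step count: 25. Longest linear sequence: 24 steps (steps 1–9 and 11–25, from 1, 2 or 4 to 36); step 10 is a one-step side branch.

**Step 17 (bears the label).** The acyl radical may fail to close. Loss of CO from the α-branched acyl radical, return of hydrogen to regenerate 26, or attack of the excited polyoxometalate on the electron-rich alkenes (electron transfer, allylic hydrogen abstraction) could each outrun a 5-endo closure whose geometry is without precedent. A weaker facial preference than expected would give the bicycle epimeric at C1 and C5. The fallback uses known chemistry and makes the cyclopropane last, by intramolecular cyclopropanation of a diazo ketone, so that no cyclopropene is needed. It sets out from 17. Deprotonation of the alkyne with n-BuLi and methylation with MeI gives the prop-1-ynyl compound F1. Hydrozirconation with Cp2Zr(H)Cl (zirconium to the methyl-bearing carbon, syn) and iodinolysis give the (E)-2-iodoalkene F2. Iodine–lithium exchange with t-BuLi and trapping with formaldehyde give the (E)-allylic alcohol F3 (methyl cis to C4), which tBuMe2SiCl/imidazole converts into the silyl ether F4. Pyridinium tosylate in methanol removes the triethylsilyl group to give the alcohol F5; TEMPO/PhI(OAc)2 in aqueous MeCN oxidises it to the acid F6; (COCl)2 gives the acid chloride F7; diazoethane converts this into the 2-diazo-3-ketone F8. Cu(acac)2 in hot toluene then closes the cyclopropane onto the C5=C6 alkene. The alkene geometry places the C6 methyl endo and the silyloxymethyl group exo, the tether enforces cis fusion and the C4 chain should take the convex face, so the route is rejoined at 27.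

**Step 11.** 1,2-Hydride migration in the rhodium carbene (to ethyl acrylate) and carbene dimerisation may consume 19 faster than the hindered, branched alkyne traps it, and the catalyst may not override the adjacent C4 stereocentre, which would erode selectivity at C6. The fallback gives up catalyst control of C6. From 17 and 19, the achiral dirhodium tetrapivalate Rh2(O2CCMe3)4 is used at −78 °C as the catalyst best suited to outrun hydride migration with 1-alkynes. It gives 20 together with its (1S) epimer F9; the two diastereomers are separated by chromatography (if necessary after step 12), F9 is discarded and the route continues from 20.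

**Step 14.** Metalation may be incomplete or unselective, because the hindered amide base has to reach a vinylic C–H bond flanked by a quaternary carbon while the doubly allylic C4–H bond offers a competing site, which would lead to isomerisation. The fallback changes the substrate and the base. It sets out from the free alcohol 21, which is treated with MeLi (2.2 equiv) in Et2O so that the lithium alkoxide directs and accelerates removal of the vinylic hydrogen; MeI then alkylates carbon selectively to give the C-methylated cyclopropenylmethanol F10. Silylation with tBuMe2SiCl/imidazole returns to the route at 24.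

**Step 20.** The strongly basic dianion may enolise or attack the C2 ketone, which would mean epimerisation at C3 or loss of material, instead of adding cleanly to the hindered aldehyde. The fallback replaces the basic dianion by a Lewis acid-mediated vinylogous aldol reaction. Keto ester 30 is doubly deprotonated with LiN(iPr)2 and silylated with Me3SiCl to the bis(trimethylsilyl) dienol ether F11, and this is added to 29 with BF3·OEt2 in CH2Cl2 at −78 °C. After aqueous work-up the same hydroxy keto ester 31 is obtained and the route continues with step 21.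

**Step 23.** Methylation may occur at the 4-oxygen, giving the isomeric 4-methoxy-2-pyranone, or the product may be hard to separate from it, because the two oxygens of the ambident hydroxypyranone differ little. The fallback avoids the hydroxypyranone altogether. It sets out from 32, which is cyclodehydrated directly with Ph3P/CCl4; this keeps the ester methoxy group as the pyranone methoxy group and bypasses steps 22 and 23, rejoining the route at 34. No new compound is made.

## Further compounds

F1 | step 17 | prop-1-ynyl analogue of 17 (alkyne terminus methylated) | CC[C@H](O[Si](C(C)C)(C(C)C)C(C)C)[C@H](C)/C=C(\C)[C@H](C#CC)[C@H](C)CO[Si](CC)(CC)CC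
F2 | step 17 | (E)-2-iodoprop-1-enyl compound from F1 (iodine trans to C4) | CC[C@H](O[Si](C(C)C)(C(C)C)C(C)C)[C@H](C)/C=C(\C)[C@H](/C=C(\C)I)[C@H](C)CO[Si](CC)(CC)CC
F3 | step 17 | (E)-allylic alcohol from F2 (3-hydroxy-2-methylprop-1-enyl group on C4, methyl cis to C4) | CC[C@H](O[Si](C(C)C)(C(C)C)C(C)C)[C@H](C)/C=C(\C)[C@H](/C=C(\C)CO)[C@H](C)CO[Si](CC)(CC)CC
F4 | step 17 | tert-butyldimethylsilyl ether of F3 | CC[C@H](O[Si](C(C)C)(C(C)C)C(C)C)[C@H](C)/C=C(\C)[C@H](/C=C(\C)CO[Si](C)(C)C(C)(C)C)[C@H](C)CO[Si](CC)(CC)CC
F5 | step 17 | primary alcohol from F4 (triethylsilyl group removed) | CC[C@H](O[Si](C(C)C)(C(C)C)C(C)C)[C@H](C)/C=C(\C)[C@H](/C=C(\C)CO[Si](C)(C)C(C)(C)C)[C@H](C)CO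
F6 | step 17 | carboxylic acid from F5 | CC[C@H](O[Si](C(C)C)(C(C)C)C(C)C)[C@H](C)/C=C(\C)[C@H](/C=C(\C)CO[Si](C)(C)C(C)(C)C)[C@H](C)C(=O)O
F7 | step 17 | acid chloride of F6 | CC[C@H](O[Si](C(C)C)(C(C)C)C(C)C)[C@H](C)/C=C(\C)[C@H](/C=C(\C)CO[Si](C)(C)C(C)(C)C)[C@H](C)C(Cl)=O
F8 | step 17 | 2-diazo-3-ketone from F7 | CC[C@H](O[Si](C(C)C)(C(C)C)C(C)C)[C@H](C)/C=C(\C)[C@H](/C=C(\C)CO[Si](C)(C)C(C)(C)C)[C@H](C)C(=O)C(C)=[N+]=[N-]
F9 | step 11 | (1S) epimer of 20 at the quaternary cyclopropene carbon | CC[C@H](O[Si](C(C)C)(C(C)C)C(C)C)[C@H](C)/C=C(\C)[C@H](C1=C[C@]1(C)C(=O)OCC)[C@H](C)CO[Si](CC)(CC)CC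
F10 | step 14 | C-methylated cyclopropenylmethanol (21 with methyl on the vinylic carbon) | CC[C@H](O[Si](C(C)C)(C(C)C)C(C)C)[C@H](C)/C=C(\C)[C@H](C1=C(C)[C@@]1(C)CO)[C@H](C)CO[Si](CC)(CC)CC
F11 | step 20 | 1-methoxy-2-methyl-1,3-bis(trimethylsilyloxy)penta-1,3-diene | CC=C(O[Si](C)(C)C)C(C)=C(OC)O[Si](C)(C)C
F0 | step 23 | none | none
A1 | alternative 1 | methyl 1,3,6-trimethyl-2-oxobicyclo[3.1.0]hexane-6-carboxylate | C1[C@H](C)C(=O)[C@@]2(C)[C@@H]1[C@]2(C)C(=O)OC
A2 | alternative 2 | 6-(but-1-en-2-yl)-2-(tert-butyldimethylsilyloxy)-1,6-dimethylbicyclo[3.1.0]hexane | C1C[C@@H](O[Si](C)(C)C(C)(C)C)[C@@]2(C)[C@@H]1[C@]2(C)C(=C)CC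
A3 | alternative 3 | 2-(tert-butyldimethylsilyloxy)-6-(4-methoxybenzyloxymethyl)-1,3,6-trimethylbicyclo[3.1.0]hex-3-ene | C1=C(C)[C@@H](O[Si](C)(C)C(C)(C)C)[C@@]2(C)[C@@H]1[C@]2(C)COCc1ccc(OC)cc1
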